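**Plan**

- Retrosynthesis: remove the enoate, the acetate and a silyl ether, and take C=CH2 back to C=O. Then cut the CH2–CH(O) bond of the five-membered ring and return the ring-fusion bond to the carbonyl carbon, so that the cyclohexanone contracts to a 1-vinylcyclopentanol silyl ether carrying a (Z)-2-substituted but-2-enal side chain.
- Forward order: the cyclopentane is made first from a bought 4-silyloxycyclopentenone (iodination, Stille coupling, conjugate addition, vinyl addition, inversion of the oxygen-bearing carbon). One Lewis acid step then closes the five-membered ring and enlarges the cyclopentane to the cyclohexanone. Ring-fusion epimerisation, acetylation, α-hydroxylation, acylation, methylenation and desilylation finish the route.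
- Enabling feature: in the six-membered ring the exocyclic methylene carbon (a latent C=O) is bonded to a ring-fusion CH, and that CH is joined through the ring CH2 to the acetoxy carbon of the five-membered ring. The unit O=C–CH–CH2–CH(O) is what a vinyl carbinol and a tethered aldehyde give by Prins attack followed by a 1,2-shift.
- Stereochemistry: the one bought stereocentre directs the isopropyl group (anti), the side chain (trans) and the vinyl addition (anti), and is then itself re-set by hydroxyl-directed reduction. The key step sets the acetoxy carbon, equilibration sets the trans ring fusion, and axial enolate hydroxylation sets the acyloxy carbon.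
- Alkene geometry: the ethylidene comes from a syn-hydrostannation carried through the Stille coupling; the (Z)-enoate comes from a syn-carbocupration.

Key step: step 11

Remark: 1, 3, 21 and all unnumbered reagents are taken as commercial. Cyclopentane intermediates are numbered C1 (carbinol/carbonyl carbon), C2 (side chain), C3 (isopropyl), C4 (oxygen), C5 (CH2); bicyclic ones are numbered as octahydroindenes (C1 ethylidene, C2 oxygen, C3a/C7a ring fusion, C4 C=O or C=CH2, C5, C6 oxygen, C7 isopropyl).

**Route**

Step 1
Reactants: 1 (S)-4-(tert-butyldimethylsilyloxy)cyclopent-2-en-1-one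
Product: 2 (S)-4-(tert-butyldimethylsilyloxy)-2-iodocyclopent-2-en-1-one
Conditions: I2, pyridine, CH2Cl2, 0 °C → rt
Reagents that add atoms: iodine II
Why: α-Iodination of the enone by the pyridine-mediated addition–iodination–elimination sequence (Baylis–Hillman-type α-halogenation) leaves the C4 stereocentre untouched.

Step 2
Reactants: 3 but-2-ynal diethyl acetal
Product: 4 (E)-tributyl(1,1-diethoxybut-2-en-2-yl)stannane
Conditions: Bu3SnH, PdCl2(PPh3)2 (cat.), THF, 0 °C → rt
Reagents that add atoms: tributyltin hydride CCCC[SnH](CCCC)CCCC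
Why: Pd-catalysed syn-hydrostannation should place tin on the carbon next to the acetal and hydrogen cis to it, so that the methyl group is cis to the acetal carbon, which fixes the later ethylidene geometry.

Step 3
Reactants: 2 (S)-4-(tert-butyldimethylsilyloxy)-2-iodocyclopent-2-en-1-one; 4 (E)-tributyl(1,1-diethoxybut-2-en-2-yl)stannane
Product: 5 (S)-4-(tert-butyldimethylsilyloxy)-2-[(Z)-1,1-diethoxybut-2-en-2-yl]cyclopent-2-en-1-one
Conditions: Pd2(dba)3, AsPh3, CuI, NMP, rt → 45 °C
Reagents that add atoms: none
Why: Stille coupling of an α-iodoenone with an alkenylstannane (copper(I)-accelerated for the 1-substituted stannane) proceeds with retention of the alkene geometry.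

Step 4
Reactants: 5 (S)-4-(tert-butyldimethylsilyloxy)-2-[(Z)-1,1-diethoxybut-2-en-2-yl]cyclopent-2-en-1-one
Product: 7 4-(tert-butyldimethylsilyloxy)-2-[(Z)-1,1-diethoxybut-2-en-2-yl]-3-isopropylcyclopentan-1-one (2,3-trans; 3,4-trans), via chloromagnesium dienolate 6 (not isolated)
Conditions: i-PrMgCl, CuBr·SMe2 (cat.), THF, −78 °C; then AcOH, −78 °C
Reagents that add atoms: isopropylmagnesium chloride CC(C)[Mg]Cl
Why: Copper-catalysed conjugate addition occurs anti to the C4 silyloxy group (as in the prostaglandin two-component coupling) and sets C3, and low-temperature α-protonation of the dienolate should give the 2,3-trans ketone while the side-chain alkene stays out of conjugation.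

Step 5
Reactants: 7 4-(tert-butyldimethylsilyloxy)-2-[(Z)-1,1-diethoxybut-2-en-2-yl]-3-isopropylcyclopentan-1-one
Product: 8 4-(tert-butyldimethylsilyloxy)-2-[(Z)-1,1-diethoxybut-2-en-2-yl]-3-isopropyl-1-vinylcyclopentan-1-ol (1-OH cis to the side chain and to 4-OTBS; vinyl trans to the side chain)
Conditions: vinylMgBr, CeCl3, THF, −78 °C
Reagents that add atoms: vinylmagnesium bromide C=C[Mg]Br
Why: The organocerium reagent adds 1,2 without enolising the acidic C2–H and attacks the carbonyl face opposite to the adjacent side chain and the cis C4 silyloxy group, which sets the tertiary carbinol.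

Step 6
Reactants: 8 4-(tert-butyldimethylsilyloxy)-2-[(Z)-1,1-diethoxybut-2-en-2-yl]-3-isopropyl-1-vinylcyclopentan-1-ol
Product: 9 2-[(Z)-1,1-diethoxybut-2-en-2-yl]-3-isopropyl-1-vinylcyclopentane-1,4-diol (1-OH and 4-OH cis)
Conditions: TBAF, THF, 0 °C → rt
Reagents that add atoms: none
Why: Fluoride cleaves the secondary TBS ether and leaves the acetal and the alkenes alone.

Step 7
Reactants: 9 2-[(Z)-1,1-diethoxybut-2-en-2-yl]-3-isopropyl-1-vinylcyclopentane-1,4-diol
Product: 10 2-[(Z)-1,1-diethoxybut-2-en-2-yl]-1-hydroxy-3-isopropyl-1-vinylcyclopentan-4-one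
Conditions: Dess–Martin periodinane, pyridine, CH2Cl2, 0 °C → rt
Reagents that add atoms: none
Why: Dess–Martin oxidation converts only the secondary alcohol, since the tertiary allylic alcohol cannot be oxidised and the pyridine buffer protects the acetal.

Step 8
Reactants: 10 2-[(Z)-1,1-diethoxybut-2-en-2-yl]-1-hydroxy-3-isopropyl-1-vinylcyclopentan-4-one
Product: 11 2-[(Z)-1,1-diethoxybut-2-en-2-yl]-3-isopropyl-1-vinylcyclopentane-1,4-diol (4-OH trans to 1-OH and cis to 3-isopropyl)
Conditions: Me4NBH(OAc)3, MeCN/AcOH, −30 °C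
Reagents that add atoms: none
Why: In this Evans–Saksena reduction the tertiary hydroxyl binds the triacetoxyborohydride and delivers hydride to its own face of the ketone, which is also the face away from the neighbouring isopropyl group, so the new C4–OH should be trans to 1-OH and cis to isopropyl.

Step 9
Reactants: 11 2-[(Z)-1,1-diethoxybut-2-en-2-yl]-3-isopropyl-1-vinylcyclopentane-1,4-diol (4-OH cis to isopropyl)
Product: 13 1-O-triethylsilyl 4-O-tert-butyldimethylsilyl ether of 11, via mono-TBS ether 12 (not isolated)
Conditions: TBSCl, imidazole, DMF, rt; then TESCl, DMAP, 50 °C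
Reagents that add atoms: tert-butyldimethylsilyl chloride CC(C)(C)[Si](C)(C)Cl; triethylsilyl chloride CC[Si](Cl)(CC)CC
Why: TBSCl silylates only the secondary alcohol and TESCl/DMAP then caps the tertiary one (standard silyl ether formation), and silyl chlorides are used instead of triflates so that the acetal is not ionised.

Step 10
Reactants: 13 1-O-triethylsilyl 4-O-tert-butyldimethylsilyl ether of 11
Product: 14 (Z)-2-[4-(tert-butyldimethylsilyloxy)-3-isopropyl-1-(triethylsilyloxy)-1-vinylcyclopent-2-yl]but-2-enal
Conditions: 10% aq. oxalic acid on SiO2, CH2Cl2, rt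
Reagents that add atoms: water O
Why: The conjugated acetal is hydrolysed under conditions mild enough to keep both silyl ethers and the (Z)-geometry of the α-substituted enal.

Step 11
Reactants: 14 (Z)-2-[4-(tert-butyldimethylsilyloxy)-3-isopropyl-1-(triethylsilyloxy)-1-vinylcyclopent-2-yl]but-2-enal
Product: 16 cis-fused (Z)-6-(tert-butyldimethylsilyloxy)-1-ethylidene-2-hydroxy-7-isopropyloctahydro-4H-inden-4-one (H-3a; H-7a; 2-OH; 6-OSi; 7-isopropyl all on one face), via stannate-bound cyclohexyl cation 15 (not isolated)
Conditions: SnCl4, 2,6-di-tert-butyl-4-methylpyridine, CH2Cl2, −78 → −40 °C; then pH 7 buffer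
Reagents that add atoms: none
Why: Proposed new method: SnCl4 binds the aldehyde, the vinyl terminus attacks the carbonyl carbon (Prins step) and the secondary cation that develops next to the silyloxy carbon C1 is quenched by a 1,2-shift of the ring bond C1–C2 (pinacol step), after which loss of Et3Si+ leaves the ketone. The closest known reaction type is the acetal-initiated pinacol-terminated Prins cyclisation of 1-alkenyl-2-(2,2-dialkoxyethyl)cycloalkanol silyl ethers (ring-enlarging cyclopentane annulation); replacing the alkoxycarbenium ion by a Lewis acid-bound conjugated aldehyde is the untested part, argued from the ready Lewis acid-promoted Prins and carbonyl-ene cyclisations of unsaturated aldehydes, and it delivers the initiator oxygen as the free hydroxyl. Mode of closure: a six-membered ring closes 6-endo with respect to the vinyl group (carbonyl oxygen exocyclic) and is contracted at once to the five-membered ring by the shift, which at the same time enlarges the cyclopentane to the cyclohexanone by inserting the former vinyl CH between C1 and C2. The carbinol centre is set in a chair transition state that is trans-diequatorially fused to the cyclopentane, in which the tin-bound oxygen is axial because an equatorial oxygen would lie in the plane of the ethylidene and clash with its cis methyl group (A1,3 strain), and this puts O cis to H at C2. C2 migrates with retention on the face it already occupies, so the new ring-fusion centre forms cis to H at C2 and is corrected in step 12. The step needs migration of C2 and not of C5 (secured by the axial C1–OSi bond, which leaves C5 in the nodal plane of the cation, and by the allylic nature of C2), attack at the carbonyl carbon and not at the β-carbon of the enal (secured by ring size) and retention of the (Z)-enal geometry (secured by −78 °C and the proton scavenger).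

Step 12
Reactants: 16 cis-fused (Z)-6-(tert-butyldimethylsilyloxy)-1-ethylidene-2-hydroxy-7-isopropyloctahydro-4H-inden-4-one
Product: 17 trans-fused (Z)-6-(tert-butyldimethylsilyloxy)-1-ethylidene-2-hydroxy-7-isopropyloctahydro-4H-inden-4-one (H-3a now trans to H-7a)
Conditions: K2CO3, MeOH, rt
Reagents that add atoms: none
Why: Base-mediated epimerisation α to the ketone (thermodynamic control) should favour the trans-fused ketone with both five-ring bonds equatorial on the chair, as is known for related cis-fused 1-alkylidene-octahydroinden-4-ones, and the axial silyloxy group is a poor leaving group under these mild conditions.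

Step 13
Reactants: 17 trans-fused (Z)-6-(tert-butyldimethylsilyloxy)-1-ethylidene-2-hydroxy-7-isopropyloctahydro-4H-inden-4-one
Product: 18 trans-fused (Z)-2-acetoxy-6-(tert-butyldimethylsilyloxy)-1-ethylidene-7-isopropyloctahydro-4H-inden-4-one
Conditions: Ac2O, pyridine, DMAP (cat.), CH2Cl2, 0 °C
Reagents that add atoms: acetic anhydride CC(=O)OC(C)=O
Why: DMAP-catalysed acetylation of the only free (allylic secondary) hydroxyl.

Step 14
Reactants: 18 trans-fused (Z)-2-acetoxy-6-(tert-butyldimethylsilyloxy)-1-ethylidene-7-isopropyloctahydro-4H-inden-4-one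
Product: 20 trans-fused (Z)-2-acetoxy-6-(tert-butyldimethylsilyloxy)-1-ethylidene-5-hydroxy-7-isopropyloctahydro-4H-inden-4-one (5-OH axial; trans to 6-OSi), via potassium enolate 19 (not isolated)
Conditions: KHMDS, THF, −78 °C; then 2-(phenylsulfonyl)-3-phenyloxaziridine, −78 °C; then AcOH
Reagents that add atoms: 2-(phenylsulfonyl)-3-phenyloxaziridine O=S(=O)(c1ccccc1)N1OC1c1ccccc1
Why: Kinetic deprotonation takes place at the CH2 and not at the ring-fusion CH, and in the enolate hydroxylation (Davis oxidation) the oxidant attacks axially on the face opposite to the axial 6-silyloxy group, which should give the axial 5-hydroxyl trans to it.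

Step 15
Reactants: 21 ethyl pent-2-ynoate
Product: 22 ethyl (Z)-3-methylpent-2-enoate
Conditions: MeLi, CuI, THF, −78 °C (Me2CuLi); then MeOH, −78 °C
Reagents that add atoms: lithium dimethylcuprate [Li+].C[Cu-]C
Why: syn-Carbocupration of the ynoate and protonation at −78 °C put methyl and hydrogen cis, so the ethyl group is cis to the ester.

Step 16
Reactants: 22 ethyl (Z)-3-methylpent-2-enoate
Product: 23 (Z)-3-methylpent-2-enoic acid
Conditions: LiOH, THF/H2O, rt; then 1 M HCl
Reagents that add atoms: lithium hydroxide [Li+].[OH-]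
Why: Saponification at room temperature keeps the geometry of the trisubstituted alkene.

Step 17
Reactants: 20 trans-fused (Z)-2-acetoxy-6-(tert-butyldimethylsilyloxy)-1-ethylidene-5-hydroxy-7-isopropyloctahydro-4H-inden-4-one; 23 (Z)-3-methylpent-2-enoic acid
Product: 25 trans-fused (Z)-2-acetoxy-6-(tert-butyldimethylsilyloxy)-1-ethylidene-7-isopropyl-4-oxooctahydro-1H-inden-5-yl (Z)-3-methylpent-2-enoate, via mixed anhydride 24 (not isolated)
Conditions: 2,4,6-trichlorobenzoyl chloride, Et3N, THF, rt; then 20, DMAP, PhMe, rt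
Reagents that add atoms: none
Why: Yamaguchi esterification acylates the hindered axial α-hydroxyl under mild conditions that should keep the (Z)-enoate geometry.

Step 18
Reactants: 25 trans-fused (Z)-2-acetoxy-6-(tert-butyldimethylsilyloxy)-1-ethylidene-7-isopropyl-4-oxooctahydro-1H-inden-5-yl (Z)-3-methylpent-2-enoate
Product: 26 trans-fused (Z)-2-acetoxy-6-(tert-butyldimethylsilyloxy)-1-ethylidene-7-isopropyl-4-methyleneoctahydro-1H-inden-5-yl (Z)-3-methylpent-2-enoate
Conditions: Zn, CH2I2, TiCl4, THF/CH2Cl2, 0 °C → rt
Reagents that add atoms: diiodomethane ICI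
Why: Takai–Lombardo methylenation is non-basic and ketone-selective, so the hindered, epimerisable α-acyloxy ketone should be converted into the exocyclic methylene without touching the two esters.

Step 19
Reactants: 26 trans-fused (Z)-2-acetoxy-6-(tert-butyldimethylsilyloxy)-1-ethylidene-7-isopropyl-4-methyleneoctahydro-1H-inden-5-yl (Z)-3-methylpent-2-enoate
Product: 27 target: trans-fused (Z)-2-acetoxy-1-ethylidene-6-hydroxy-7-isopropyl-4-methyleneoctahydro-1H-inden-5-yl (Z)-3-methylpent-2-enoate
Conditions: HF·pyridine, THF, 0 °C → rt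
Reagents that add atoms: none
Why: Fluoride-mediated desilylation removes the secondary TBS ether without ester cleavage, and acyl migration is not expected because the vicinal oxygens are trans-diaxial.

**Compound list**

1 | (S)-4-(tert-butyldimethylsilyloxy)cyclopent-2-en-1-one | O=C1C=C[C@@H](O[Si](C)(C)C(C)(C)C)C1 | starting material
2 | (S)-4-(tert-butyldimethylsilyloxy)-2-iodocyclopent-2-en-1-one | O=C1C(I)=C[C@@H](O[Si](C)(C)C(C)(C)C)C1 | intermediate
3 | but-2-ynal diethyl acetal | CC#CC(OCC)OCC | starting material
4 | (E)-tributyl(1,1-diethoxybut-2-en-2-yl)stannane | C/C=C(/[Sn](CCCC)(CCCC)CCCC)C(OCC)OCC | intermediate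
5 | (S)-4-(tert-butyldimethylsilyloxy)-2-[(Z)-1,1-diethoxybut-2-en-2-yl]cyclopent-2-en-1-one | O=C1C(/C(=C/C)C(OCC)OCC)=C[C@@H](O[Si](C)(C)C(C)(C)C)C1 | intermediate
6 | chloromagnesium dienolate of 7 | Cl[Mg]OC1=C(/C(=C/C)C(OCC)OCC)[C@H](C(C)C)[C@@H](O[Si](C)(C)C(C)(C)C)C1 | intermediate
7 | 4-(tert-butyldimethylsilyloxy)-2-[(Z)-1,1-diethoxybut-2-en-2-yl]-3-isopropylcyclopentan-1-one (2,3-trans; 3,4-trans) | O=C1[C@@H](/C(=C/C)C(OCC)OCC)[C@H](C(C)C)[C@@H](O[Si](C)(C)C(C)(C)C)C1 | intermediate
8 | 4-(tert-butyldimethylsilyloxy)-2-[(Z)-1,1-diethoxybut-2-en-2-yl]-3-isopropyl-1-vinylcyclopentan-1-ol (1-OH cis to side chain and 4-OTBS) | O[C@@]1(C=C)[C@@H](/C(=C/C)C(OCC)OCC)[C@H](C(C)C)[C@@H](O[Si](C)(C)C(C)(C)C)C1 | intermediate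
9 | 2-[(Z)-1,1-diethoxybut-2-en-2-yl]-3-isopropyl-1-vinylcyclopentane-1,4-diol (1-OH and 4-OH cis) | O[C@@]1(C=C)[C@@H](/C(=C/C)C(OCC)OCC)[C@H](C(C)C)[C@@H](O)C1 | intermediate
10 | 2-[(Z)-1,1-diethoxybut-2-en-2-yl]-1-hydroxy-3-isopropyl-1-vinylcyclopentan-4-one | O[C@@]1(C=C)[C@@H](/C(=C/C)C(OCC)OCC)[C@H](C(C)C)C(=O)C1 | intermediate
11 | 2-[(Z)-1,1-diethoxybut-2-en-2-yl]-3-isopropyl-1-vinylcyclopentane-1,4-diol (4-OH trans to 1-OH, cis to isopropyl) | O[C@@]1(C=C)[C@@H](/C(=C/C)C(OCC)OCC)[C@H](C(C)C)[C@H](O)C1 | intermediate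
12 | 4-O-tert-butyldimethylsilyl ether of 11 | O[C@@]1(C=C)[C@@H](/C(=C/C)C(OCC)OCC)[C@H](C(C)C)[C@H](O[Si](C)(C)C(C)(C)C)C1 | intermediate
13 | 1-O-triethylsilyl 4-O-tert-butyldimethylsilyl ether of 11 | CC[Si](CC)(CC)O[C@@]1(C=C)[C@@H](/C(=C/C)C(OCC)OCC)[C@H](C(C)C)[C@H](O[Si](C)(C)C(C)(C)C)C1 | intermediate
14 | (Z)-2-[4-(tert-butyldimethylsilyloxy)-3-isopropyl-1-(triethylsilyloxy)-1-vinylcyclopent-2-yl]but-2-enal | CC[Si](CC)(CC)O[C@@]1(C=C)[C@@H](/C(=C/C)C=O)[C@H](C(C)C)[C@H](O[Si](C)(C)C(C)(C)C)C1 | intermediate
15 | stannate-bound bicyclic cyclohexyl cation formed in the Prins step | CC[Si](CC)(CC)O[C@@]1([CH+]C[C@@H]2O[Sn-](Cl)(Cl)(Cl)Cl)[C@@H](/C2=C/C)[C@H](C(C)C)[C@H](O[Si](C)(C)C(C)(C)C)C1 | intermediate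
16 | cis-fused (Z)-6-(tert-butyldimethylsilyloxy)-1-ethylidene-2-hydroxy-7-isopropyloctahydro-4H-inden-4-one | O=C1[C@H]2C[C@H](O)/C(=C\C)[C@H]2[C@H](C(C)C)[C@H](O[Si](C)(C)C(C)(C)C)C1 | intermediate
17 | trans-fused (Z)-6-(tert-butyldimethylsilyloxy)-1-ethylidene-2-hydroxy-7-isopropyloctahydro-4H-inden-4-one | O=C1[C@@H]2C[C@H](O)/C(=C\C)[C@H]2[C@H](C(C)C)[C@H](O[Si](C)(C)C(C)(C)C)C1 | intermediate
18 | trans-fused (Z)-2-acetoxy-6-(tert-butyldimethylsilyloxy)-1-ethylidene-7-isopropyloctahydro-4H-inden-4-one | O=C1[C@@H]2C[C@H](OC(C)=O)/C(=C\C)[C@H]2[C@H](C(C)C)[C@H](O[Si](C)(C)C(C)(C)C)C1 | intermediate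
19 | potassium enolate of 18 (C4=C5) | [K+].[O-]C=1[C@@H]2C[C@H](OC(C)=O)/C(=C\C)[C@H]2[C@H](C(C)C)[C@H](O[Si](C)(C)C(C)(C)C)C=1 | intermediate
20 | trans-fused (Z)-2-acetoxy-6-(tert-butyldimethylsilyloxy)-1-ethylidene-5-hydroxy-7-isopropyloctahydro-4H-inden-4-one | O=C1[C@@H]2C[C@H](OC(C)=O)/C(=C\C)[C@H]2[C@H](C(C)C)[C@H](O[Si](C)(C)C(C)(C)C)[C@H]1O | intermediate
21 | ethyl pent-2-ynoate | CCC#CC(=O)OCC | starting material
22 | ethyl (Z)-3-methylpent-2-enoate | CCOC(=O)/C=C(/C)CC | intermediate
23 | (Z)-3-methylpent-2-enoic acid | OC(=O)/C=C(/C)CC | intermediate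
24 | (Z)-3-methylpent-2-enoic 2,4,6-trichlorobenzoic anhydride | O=C(/C=C(/C)CC)OC(=O)c1c(Cl)cc(Cl)cc1Cl | intermediate
25 | trans-fused (Z)-2-acetoxy-6-(tert-butyldimethylsilyloxy)-1-ethylidene-7-isopropyl-4-oxooctahydro-1H-inden-5-yl (Z)-3-methylpent-2-enoate | O=C1[C@@H]2C[C@H](OC(C)=O)/C(=C\C)[C@H]2[C@H](C(C)C)[C@H](O[Si](C)(C)C(C)(C)C)[C@H]1OC(=O)/C=C(/C)CC | intermediate
26 | trans-fused (Z)-2-acetoxy-6-(tert-butyldimethylsilyloxy)-1-ethylidene-7-isopropyl-4-methyleneoctahydro-1H-inden-5-yl (Z)-3-methylpent-2-enoate | C=C1[C@@H]2C[C@H](OC(C)=O)/C(=C\C)[C@H]2[C@H](C(C)C)[C@H](O[Si](C)(C)C(C)(C)C)[C@H]1OC(=O)/C=C(/C)CC | intermediate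
27 | trans-fused (Z)-2-acetoxy-1-ethylidene-6-hydroxy-7-isopropyl-4-methyleneoctahydro-1H-inden-5-yl (Z)-3-methylpent-2-enoate | C=C1[C@@H]2C[C@H](OC(C)=O)/C(=C\C)[C@H]2[C@H](C(C)C)[C@H](O)[C@H]1OC(=O)/C=C(/C)CC | target

**Step count and risks**

Total step count: 19. Longest linear sequence: 16 (steps 1, 3 to 14, 17 to 19).

Step 11 (bears the label). The Lewis acid-bound conjugated aldehyde may be too weak an electrophile for the unactivated vinyl group; the tertiary allylic silyl ether may ionise first; or the (Z)-enal may isomerise before it cyclises. The fallback uses the precedented initiator, a full alkoxycarbenium ion. It sets out from 14. The aldehyde is converted with 2-naphthylmethyl trimethylsilyl ether and catalytic TMSOTf at −78 °C (Noyori acetalisation) into the bis(2-naphthylmethyl) acetal F1. SnCl4 at −78 °C then effects the acetal-initiated pinacol-terminated Prins cyclisation to give the cis-fused 2-(2-naphthylmethoxy) hydrindanone F2. Oxidative removal of the naphthylmethyl ether with DDQ in wet CH2Cl2 comes back to the route at 16.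

Step 12. The equilibrium may not lie far enough on the trans side, or enolisation towards C5 may lead to β-elimination of the silyloxy group before the ring-fusion centre has equilibrated. The fallback replaces thermodynamic control by a kinetic, stereoelectronically controlled protonation. It sets out from 16. TMSI/hexamethyldisilazane gives the more substituted (ring-fusion) silyl enol ether, with the hydroxyl silylated as well: bis-trimethylsilyl compound F3. Fluoride cleavage in the presence of acetic acid at −78 °C then protonates the ring-fusion enolate axially, anti to the pseudo-axial hydrogen at C7a, and frees the hydroxyl, which comes back to the route at 17.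

Step 4. The Grignard reagent may add 1,2 to the hindered cross-conjugated dienone; the dienolate may be protonated at the γ-carbon, which moves the alkene into conjugation and destroys the ethylidene geometry; or the facial selectivity at C2 may be poor. The fallback forms the C2–alkenyl bond on the saturated ring instead. It sets out from 1. Copper-catalysed addition of i-PrMgCl with TMSCl trapping gives the 3,4-trans enol silane F4. Stannane 4 is converted with iodine into the alkenyl iodide F5, with retention of geometry. Palladium-catalysed α-alkenylation of F4 with F5 (Bu3SnF activation) comes back to the route at 7.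

Further compounds
F1 | step 11 | bis(2-naphthylmethyl) acetal of 14 | CC[Si](CC)(CC)O[C@@]1(C=C)[C@@H](/C(=C/C)C(OCc2ccc3ccccc3c2)OCc2ccc3ccccc3c2)[C@H](C(C)C)[C@H](O[Si](C)(C)C(C)(C)C)C1
F2 | step 11 | cis-fused (Z)-6-(tert-butyldimethylsilyloxy)-1-ethylidene-7-isopropyl-2-(2-naphthylmethoxy)octahydro-4H-inden-4-one | O=C1[C@H]2C[C@H](OCc3ccc4ccccc4c3)/C(=C\C)[C@H]2[C@H](C(C)C)[C@H](O[Si](C)(C)C(C)(C)C)C1
F3 | step 12 | ring-fusion trimethylsilyl enol ether of 16 with 2-O-trimethylsilyl group | C[Si](C)(C)OC1=C2C[C@H](O[Si](C)(C)C)/C(=C\C)[C@H]2[C@H](C(C)C)[C@H](O[Si](C)(C)C(C)(C)C)C1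
F4 | step 4 | 4-(tert-butyldimethylsilyloxy)-3-isopropyl-1-(trimethylsilyloxy)cyclopent-1-ene (3,4-trans) | C[Si](C)(C)OC1=C[C@H](C(C)C)[C@@H](O[Si](C)(C)C(C)(C)C)C1
F5 | step 4 | (E)-1,1-diethoxy-2-iodobut-2-ene | C/C=C(/I)C(OCC)OCC
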